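## Retrosynthetic overview
1. Ring A = C1–C6 (methylidene, OH, Br, CMe2) and ring B = C6–C11 (Cl, tertiary OH). Locants are those of (3R,4S,6S,8S,9R)-4-bromo-8-chloro-5,5,9-trimethyl-1-methylidenespiro[5.5]undecane-3,9-diol.
2. The target comes from MeMgBr addition to an α-chloro ketone (sets C9). That ketone comes from a catalytic desymmetrising α-chlorination of a spiro ketone whose ring B is still symmetric (sets C8 and the spiro centre C6).
3. The spiro ketone comes from an acyclic bromomethyl ketone bearing a 1,1-disubstituted alkene and a terminal alkyne. One reductive radical cascade closes ring B first (6-endo) and then ring A (6-exo-dig, leaving the exocyclic methylene).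
4. The cascade substrate already carries the anti bromohydrin (C3, C4). It is set by enamine-catalysed α-bromination of an aldehyde followed by Cornforth-controlled propargylation.
5. The aldehyde comes from copper-catalysed 1,4-addition of an alkenyl Grignard reagent to prenal, which builds the CMe2 carbon next to the future spiro carbon. The alkenyl bromide comes from acetylacetone and 2,3-dibromopropene.

Assumption: for each chiral organocatalyst of step 4 and its fallback the antipode named is taken to give the drawn configuration; if the sense of induction is opposite, the mirror-image catalyst is used.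

## Route

Step 1
Reactants: 1 pentane-2,4-dione; 2 2,3-dibromoprop-1-ene
Product: 4 5-bromohex-5-en-2-one, via 3-(2-bromoallyl)pentane-2,4-dione 3 (not isolated)
Conditions: K2CO3 (1.1 equiv), EtOH, reflux, 16 h
Reagents that add atoms: none
Why: The potassium enolate of 1 is C-alkylated at the allylic bromide of 2 (SN2, the vinylic bromide is inert) and diketone 3 then loses one acetyl group to ethanol by retro-Claisen cleavage under the same conditions, the classical one-pot acetylacetone route to allylacetones, with no stereocentre formed.

Step 2
Reactants: 4 5-bromohex-5-en-2-one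
Product: 6 [(5-bromohexa-1,5-dien-2-yl)oxy]tri(propan-2-yl)silane, via lithium enolate 5 (not isolated)
Conditions: LiN(iPr)2 (1.05 equiv), THF, −78 °C; iPr3SiOTf (1.1 equiv), −78 → 0 °C
Reagents that add atoms: triisopropylsilyl trifluoromethanesulfonate, CC(C)[Si](C(C)C)(C(C)C)OS(=O)(=O)C(F)(F)F
Why: Kinetic deprotonation of the methyl ketone at CH3 followed by O-silylation gives the terminal silyl enol ether, which masks the ketone towards the organometallic step and marks the carbon that will later carry the radical precursor, with no stereocentre formed.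

Step 3
Reactants: 6 [(5-bromohexa-1,5-dien-2-yl)oxy]tri(propan-2-yl)silane; 7 3-methylbut-2-enal (prenal)
Product: 10 3,3-dimethyl-4-methylidene-7-[tri(propan-2-yl)silyloxy]oct-7-enal, via alkenylmagnesium bromide 8 (not isolated), via trimethylsilyl enol ether 9 (not isolated)
Conditions: Mg, THF, 45 °C; then CuBr·SMe2 (10 mol %), Me3SiCl (2 equiv), DMPU, 7, −78 → −40 °C; then 1 M aq citric acid, THF, 0 °C, 10 min
Reagents that add atoms: none
Why: Copper-catalysed, chlorosilane-accelerated conjugate addition of an alkenyl Grignard reagent to a β,β-disubstituted enal builds the quaternary CMe2 carbon next to the sp2 carbon that becomes the spiro centre, trapping as 9 suppresses 1,2-addition, and mild acid cleaves only the far more labile aldehyde-derived trimethylsilyl enol ether, with no stereocentre formed.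

Step 4
Reactants: 10 3,3-dimethyl-4-methylidene-7-[tri(propan-2-yl)silyloxy]oct-7-enal
Product: 13 (7S,8R)-1,7-dibromo-8-hydroxy-6,6-dimethyl-5-methylideneundec-10-yn-2-one, via bromo aldehyde 11 (not isolated), via dibromo keto aldehyde 12 (not isolated)
Conditions: (a) (2R,5R)-2,5-diphenylpyrrolidine (20 mol %), PhCO2H (20 mol %), H2O (2 equiv), 4,4-dibromo-2,6-di-tert-butylcyclohexa-2,5-dien-1-one (1.05 equiv), CH2Cl2–pentane, −24 °C; (b) NBS (1.0 equiv), −40 °C, 15 min, cold silica plug; (c) allenylboronic acid pinacol ester (1.3 equiv), (R)-3,3'-bis(2,4,6-triisopropylphenyl)-1,1'-binaphthyl-2,2'-diyl hydrogen phosphate (5 mol %), 4 Å sieves, toluene, −20 °C; aq work-up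
Reagents that add atoms: 4,4-dibromo-2,6-di-tert-butylcyclohexa-2,5-dien-1-one, CC(C)(C)C1=CC(Br)(Br)C=C(C(C)(C)C)C1=O; N-bromosuccinimide, O=C1CCC(=O)N1Br; allenylboronic acid pinacol ester, C=C=CB1OC(C)(C)C(C)(C)O1
Why: Enamine-catalysed asymmetric α-bromination (precedented for 3,3-dimethylbutanal) sets the C–Br centre as S because the C2-symmetric amine shields one enamine face, NBS then turns the regiodefined silyl enol ether into the bromomethyl ketone far faster than it touches the alkenes, and the closed six-membered SE2' allenylboration attacks only the aldehyde in the Cornforth conformation (C–Br anti to C=O, attack opposite the tertiary alkyl group), reinforced by the matched chiral phosphoric acid, which gives the anti bromohydrin with the R carbinol.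

Step 5
Reactants: 13 (7S,8R)-1,7-dibromo-8-hydroxy-6,6-dimethyl-5-methylideneundec-10-yn-2-one
Product: 14 (8S,9R)-8-bromo-9-hydroxy-7,7-dimethyl-11-methylidenespiro[5.5]undecan-3-one
Conditions: fac-Ir(ppy)3 (1 mol %), diethyl 2,6-dimethyl-1,4-dihydropyridine-3,5-dicarboxylate (Hantzsch ester, 1.3 equiv, added over 8 h), K2HPO4 (2 equiv), degassed MeCN (0.005 M), 450 nm LEDs, 25 °C
Reagents that add atoms: none
Why: Proposed new method: photoexcited Ir(ppy)3 cleaves only the activated C–Br bond of the bromomethyl ketone, the electrophilic α-keto radical adds to the CH2 end of the electron-rich 1,1-disubstituted alkene (6-endo, the known preference of 2-oxohex-5-enyl radicals and the only open mode because 5-exo attack would hit the carbon bearing the tertiary alkyl group) to close ring B, the nucleophilic tertiary radical at the future spiro carbon then closes ring A by 6-exo-dig attack on the alkyne, helped by the gem-dimethyl effect, and the very reactive vinyl radical takes hydrogen from the slowly added Hantzsch ester to leave the exocyclic methylene; the closest known reaction types are visible-light reductive radical cyclisations of α-bromo carbonyl compounds and atom-transfer or tin hydride polycyclisations of α-halo ketones, the two existing stereocentres are spectators, and the new quaternary carbon is not yet stereogenic because ring B is symmetric.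

Step 6
Reactants: 14 (8S,9R)-8-bromo-9-hydroxy-7,7-dimethyl-11-methylidenespiro[5.5]undecan-3-one
Product: 15 (2S,6S,8S,9R)-8-bromo-2-chloro-9-hydroxy-7,7-dimethyl-11-methylidenespiro[5.5]undecan-3-one
Conditions: NCS (1.0 equiv), enantiopure trans-4,5-diphenylimidazolidine (20 mol %) of the handedness required for 15, 2-nitrobenzoic acid (50 mol %), MeCN, −24 °C
Reagents that add atoms: N-chlorosuccinimide, O=C1CCC(=O)N1Cl
Why: Enamine-catalysed enantioselective α-chlorination of a cyclohexanone with NCS is used here as a desymmetrisation: ring B is a locked chair with the CMe2 carbon equatorial and the methylidene-bearing carbon axial, so chlorine enters anti to that axial group and ends equatorial, cis to the CMe2 carbon, while the C2-symmetric catalyst decides which of the two α-methylene groups reacts, so the C–Cl centre (S) and the spiro centre (S) are fixed in the same event.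

Step 7
Reactants: 15 (2S,6S,8S,9R)-8-bromo-2-chloro-9-hydroxy-7,7-dimethyl-11-methylidenespiro[5.5]undecan-3-one
Product: 16 (3R,4S,6S,8S,9R)-4-bromo-8-chloro-5,5,9-trimethyl-1-methylidenespiro[5.5]undecane-3,9-diol (target)
Conditions: MeMgBr (3 equiv), Et2O, −78 °C; then H2O at −78 °C
Reagents that add atoms: methylmagnesium bromide, C[Mg]Br
Why: Grignard 1,2-addition to an α-chloro ketone gives the cis chlorohydrin, as with 2-chlorocyclohexanone: after the first equivalent has deprotonated the secondary alcohol, methyl attacks the locked chair from the equatorial side, trans to the neighbouring equatorial chlorine, so CH3 ends equatorial and OH axial (C9 R), and neither cis halohydrin alkoxide can reach the anti arrangement needed for epoxide closure at −78 °C.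

## Compound list
1 | pentane-2,4-dione | CC(=O)CC(C)=O | starting material
2 | 2,3-dibromoprop-1-ene | C=C(Br)CBr | starting material
3 | 3-(2-bromoprop-2-en-1-yl)pentane-2,4-dione | CC(=O)C(CC(Br)=C)C(C)=O | intermediate
4 | 5-bromohex-5-en-2-one | CC(=O)CCC(Br)=C | intermediate
5 | lithium 5-bromohexa-1,5-dien-2-olate | [Li+].[O-]C(=C)CCC(Br)=C | intermediate
6 | [(5-bromohexa-1,5-dien-2-yl)oxy]tri(propan-2-yl)silane | C=C(CCC(Br)=C)O[Si](C(C)C)(C(C)C)C(C)C | intermediate
7 | 3-methylbut-2-enal | CC(C)=CC=O | starting material
8 | {5-[tri(propan-2-yl)silyloxy]hexa-1,5-dien-2-yl}magnesium bromide | C=C(CCC(=C)[Mg]Br)O[Si](C(C)C)(C(C)C)C(C)C | intermediate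
9 | 1-(trimethylsilyloxy)-3,3-dimethyl-4-methylidene-7-[tri(propan-2-yl)silyloxy]octa-1,7-diene (E/Z mixture) | C[Si](C)(C)OC=CC(C)(C)C(=C)CCC(=C)O[Si](C(C)C)(C(C)C)C(C)C | intermediate
10 | 3,3-dimethyl-4-methylidene-7-[tri(propan-2-yl)silyloxy]oct-7-enal | O=CCC(C)(C)C(=C)CCC(=C)O[Si](C(C)C)(C(C)C)C(C)C | intermediate
11 | (2S)-2-bromo-3,3-dimethyl-4-methylidene-7-[tri(propan-2-yl)silyloxy]oct-7-enal | O=C[C@@H](Br)C(C)(C)C(=C)CCC(=C)O[Si](C(C)C)(C(C)C)C(C)C | intermediate
12 | (2S)-2,8-dibromo-3,3-dimethyl-4-methylidene-7-oxooctanal | O=C[C@@H](Br)C(C)(C)C(=C)CCC(=O)CBr | intermediate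
13 | (7S,8R)-1,7-dibromo-8-hydroxy-6,6-dimethyl-5-methylideneundec-10-yn-2-one | C#CC[C@@H](O)[C@@H](Br)C(C)(C)C(=C)CCC(=O)CBr | intermediate
14 | (8S,9R)-8-bromo-9-hydroxy-7,7-dimethyl-11-methylidenespiro[5.5]undecan-3-one | C=C1C[C@@H](O)[C@@H](Br)C(C)(C)C12CCC(=O)CC2 | intermediate
15 | (2S,6S,8S,9R)-8-bromo-2-chloro-9-hydroxy-7,7-dimethyl-11-methylidenespiro[5.5]undecan-3-one | C=C1C[C@@H](O)[C@@H](Br)C(C)(C)[C@]12CCC(=O)[C@@H](Cl)C2 | intermediate
16 | (3R,4S,6S,8S,9R)-4-bromo-8-chloro-5,5,9-trimethyl-1-methylidenespiro[5.5]undecane-3,9-diol | C=C1C[C@@H](O)[C@@H](Br)C(C)(C)[C@]12CC[C@@](C)(O)[C@@H](Cl)C2 | target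

## Step count and risks
Total step count: 7. Longest linear sequence: 7.

**Step 5 (radical bicyclisation).** The likely failures are early hydrogen transfer to the α-keto or tertiary radical, and some 7-endo closure. The fallback runs the bicyclisation as a non-reductive iodine-atom-transfer chain. Radicals trapped too early as iodides re-enter that chain, so nothing is lost to reduction.
- It sets out from 13, and NaI in acetone gives the iodomethyl ketone F1.
- Irradiation of F1 with (Bu3Sn)2 (10 mol %) in benzene still closes both rings in one operation. It ends by iodine transfer to the vinyl radical, giving the exocyclic vinyl iodide F2 (E/Z mixture).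
- Pd(PPh3)4 with HCO2Na in DMF replaces the vinylic iodine by hydrogen without touching the secondary bromide, and the route is rejoined at 14.

**Step 6 (desymmetrising chlorination).** The likely failures are incomplete discrimination of the two α-methylene groups and over-chlorination. The fallback separates the selection event from the halogenation.
- It sets out from 14. The hydroxyl is capped in the flask with Me3SiCl/Et3N.
- Lithium bis[(R)-1-phenylethyl]amide with LiCl and Me3SiCl as internal quench (THF, −100 °C) then removes one of the two axial α-hydrogens. This gives the scalemic bis(trimethylsilyl) enol ether F3.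
- NCS in CH2Cl2 at −78 °C chlorinates F3 regiospecifically anti to the axial substituent. Citric acid in MeOH frees the alcohol, and the route is rejoined at 15.

**Step 4 (telescoped bromination, bromination, propargylation).** The likely failures are competition of the silyl enol ether for the bromine source, alkylation of the amine catalyst by the bromomethyl ketone, and erosion of ee on handling. The fallback installs a less reactive radical handle before the asymmetric step, so the aldehyde is the only nucleophilic site.
- It sets out from 10, and NCS in THF–H2O at −20 °C gives the chloromethyl keto aldehyde F4.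
- The same enamine bromination gives the bromo chloro keto aldehyde F5, and allenylboration gives the chloromethyl ketone bromohydrin F6.
- F6 is submitted to the conditions of step 5 with NaI (1.5 equiv) added. Halide exchange generates the iodomethyl ketone F1 in the flask, and the same cascade rejoins the route at 14.

## Further compounds
F1 | step 5 | (7S,8R)-7-bromo-8-hydroxy-1-iodo-6,6-dimethyl-5-methylideneundec-10-yn-2-one | C#CC[C@@H](O)[C@@H](Br)C(C)(C)C(=C)CCC(=O)CI
F2 | step 5 | (8S,9R)-8-bromo-9-hydroxy-11-(iodomethylidene)-7,7-dimethylspiro[5.5]undecan-3-one (E/Z mixture) | IC=C1C[C@@H](O)[C@@H](Br)C(C)(C)C12CCC(=O)CC2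
F3 | step 6 | {[(6S,8S,9R)-8-bromo-7,7-dimethyl-11-methylidene-9-(trimethylsilyloxy)spiro[5.5]undec-2-en-3-yl]oxy}trimethylsilane | C=C1C[C@@H](O[Si](C)(C)C)[C@@H](Br)C(C)(C)[C@]12CCC(O[Si](C)(C)C)=CC2
F4 | step 4 | 8-chloro-3,3-dimethyl-4-methylidene-7-oxooctanal | O=CCC(C)(C)C(=C)CCC(=O)CCl
F5 | step 4 | (2S)-2-bromo-8-chloro-3,3-dimethyl-4-methylidene-7-oxooctanal | O=C[C@@H](Br)C(C)(C)C(=C)CCC(=O)CCl
F6 | step 4 | (7S,8R)-7-bromo-1-chloro-8-hydroxy-6,6-dimethyl-5-methylideneundec-10-yn-2-one | C#CC[C@@H](O)[C@@H](Br)C(C)(C)C(=C)CCC(=O)CCl
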